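0.0932 M of protic impurity is the crossover level of this flask: the concentration at which the quench removes starting material as fast as the route through the intermediate does, reckoned with the capture held at its value for c(second nucleophile) as charged.

starting material 1.0 M; second nucleophile 1.00 M; protic impurity 0.500 M; solid first nucleophile 0.600 M; time 40 h

    starting material ⇌ intermediate (K1 = 0.0030, k1 = 7.3 × 10⁻⁴ min⁻¹)
    first nucleophile + intermediate → target (k2 = 0.44 M⁻¹ min⁻¹)
    second nucleophile + intermediate → other capture product (k3 = 0.43 M⁻¹ min⁻¹)
    starting material + protic impurity → quenched substrate (k4 = 0.0050 M⁻¹ min⁻¹)
    solid first nucleophile ⇌ first nucleophile, rate k5*(cs5 - [first nucleophile]) while solid is left; crystals form when [first nucleophile] > cs5 (cs5 = 0.48 M, k5 = 4.6 × 10⁻⁴ min⁻¹)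
    starting material + intermediate → side product (k6 = 3.6 × 10⁻⁴ M⁻¹ min⁻¹)

- a species is counted by the starting material in it: one side product counts as two
- given per volume of solution although it is solid: solid first nucleophile
- at the start none of the solid first nucleophile is in solution
- the reaction counts as stopped when no species that holds the starting material changes by six tenths of a point or more over the second half of the time
- run time (flask): 40 h

- which holds at 40 h: what has brought the reaction to rest, or that it has not come to rest (for what has run out or reacted, a solid counts together with what of it has only dissolved) (the first nucleophile has run out first / all of the starting material has reacted / the second nucleophile has run out first / it is still moving / forward and back rates have come level)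
- part of the starting material gone at 40 h
- the target standing at 40 h, as a percentage of the starting material charged
- the other capture product standing at 40 h, as a percentage of the starting material charged

Here is how I get that level. The first nucleophile starts undissolved, so I let the second nucleophile do the capturing. Its reversible formation by itself gives a relaxation half-life of 2.84 min, short against 40 h, so I treat the intermediate as steady. It falls back at 0.243 min⁻¹ and is captured at 0.430 min⁻¹, so 63.9% of what ionises goes on. The starting material therefore leaks away with a pseudo-first-order constant of 4.66 × 10⁻⁴ min⁻¹, which I hold through the run, assuming that the first nucleophile replaces what the second loses. The quench constant, the rate constant times c(protic impurity), starts at 0.00250 min⁻¹, which is 5.36 times the leak. The crossover is the leak divided by that rate constant.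

Now the curve. c(starting material) starts with a slope of 0.00297 M min⁻¹. Dividing the two rate laws gives its path against the impurity: it loses what the impurity has lost, plus the crossover level times ln(charge over present impurity). At the crossover this leaves 0.437 M, and taking the mean of this and the charge as c(starting material) in the quench puts this knee near 7.79 h. Past the knee I let the remaining impurity take its 0.0932 M, and the other 0.344 M decays with the leak. That gives 0.140 M at the end, a conversion of 86.0%. Capture in this reckoning comes to 0.360 M, less than the second nucleophile charged, and the tail falls to 57.2% of itself over the second half, so I call the flask still moving. How capture divides, I do not reckon.

The forecast says it is still moving, with conversion 86% (82% to 90%), target 5% (3.5% to 7%) and other capture product 32% (28% to 36%), on the ground that “The second nucleophile takes most of the capture because it is in solution from the start”.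

The simulation gives it is still moving, conversion 85.9%, target 5.04% and other capture product 31.7%.

In this flask the protic impurity stands at 0.199 M after 4.00 h, above the crossover, and at 0.0299 M after 20.0 h, below it. For the neighbour charged with 0.40 M of second nucleophile, the same reckoning puts the crossover lower, at 0.0605 M. After 40.0 h that neighbour holds 49.5% quenched substrate and 21.3% starting material.

The constants used here were drawn at random within sensible limits.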